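The earlier runs and the new flask were generated by integration for substances that don't exist.

I began at the last readings of the two earlier runs, with the charges beside them.

in all of them: left-handed substrate 0.050 M; right-handed substrate 0.050 M; gas 29 mM (held); impurity 14 µM
- summer: free catalyst 25 µM; run made earlier
- midnight: free catalyst 38 µM; run made earlier
- flask: free catalyst 50 µM

- summer (time / d: left-handed product / %, left-handed substrate / %): 0.417: 2.3, 48.4; 0.833: 1.6, 46.8; 1.25: 4.3, 42.7; 1.67: 10.3, 40.7; 2.08: 13.4, 35.7; 2.50: 16.3, 34.8
- midnight (time / d: left-handed product / %, left-handed substrate / %): 0.208: 0, 49.0; 0.333: 0, 46.5; 0.500: 3.6, 46.0; 0.833: 7.1, 42.0; 1.67: 14.0, 33.4; 2.50: 22.6, 25.8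

(each reading ± 1 percentage point)

- free catalyst is single-handed; left-handed substrate and right-handed substrate are mirror images of each other, charged as a racemate, each of them at the stated concentration
- at the start none of the gas is in solution

1. apparent order in free catalyst when 5.0% of the left-handed substrate and right-handed substrate together are converted (percent change of the rate of making left-handed product for one percent more free catalyst charged)

I read the last rows against each other. At 2.50 d the summer run stood at 16.3% left-handed product and 34.8% left-handed substrate. The midnight run stood at 22.6% and 25.8%. Adding product made to substrate lost, these readings put the midnight run 1.49 times as far on, with 1.52 times the charge of free catalyst.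

Then I reckoned with what is left, not with what is charged. I assumed that each impurity takes one free catalyst for good (catalyst poisoning). On that assumption, 72.0% of the catalyst in the flask stays free. I call this share, one minus impurity over catalyst, the fraction left. It was 44.0% in the summer run and 63.2% in the midnight run.

So, on that assumption, working catalyst rose 2.18 times between the runs, more than the charge did. My reading of the order in working catalyst was therefore 0.507. With impurity held fixed, one percent more charge makes one percent divided by the fraction left more working catalyst, so, taking that order from the late readings over to 5.0% conversion, I reckoned 0.705 for the flask, against the forecast of 0.35: “the rate saturates with catalyst”.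

The flask gave 0.69.

    reagent + free catalyst + left-handed substrate → free catalyst + left-handed product (k = 8.39 /M²/s)
    reagent + free catalyst + right-handed substrate → free catalyst + right-handed product (k = 3.11 /M²/s)
    gas ⇌ reagent, rate k3*(csat - [reagent]) (kL = 1.87 × 10⁻⁵ /s)
    free catalyst + impurity → spent catalyst (k = 540 /M/s)

At 0.436 d the flask held 72.0% of its catalyst free and 28.0% spent, the free share matching the fraction left of 72.0%. Per free catalyst, with impurity as charged, the impurity step ran at 650 /d, which is 404 times the constant of 1.62 /d for gas uptake as reagent, and in the flask at 0.400 d impurity stood at 0% of its charge, while reagent had reached 35.6% of saturation.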